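## Structural features

The target 36 is a linear array of three parts: ring A, a benzene with four substituents (a methoxy group flanked by a methyl group and by the benzylic methylene, and a free hydroxyl para to the methoxy group); a six-carbon linker; and ring B, a cyclopentane. The linker runs from the benzylic CH2 through an (E)-trisubstituted alkene, whose methyl group is cis to the benzylic CH2, to a CH2, a ketone and a further CH2 bonded to C2 of ring B. Ring B holds the only two stereocentres, C1 and C2: adjacent, both quaternary, both R, each methylated. The methyl groups are cis, so the keto-methylene arm on C2 and the acyl group on C1 share one face; the acyl group is an (E)-enone ending in a tertiary carbinol. The fragile points are the chain alkene (β,γ to the ketone, able to slip into conjugation), the 1,5-relationship of the two carbonyl groups (aldol ring closure under base), the electron-rich phenol (oxidation to a quinone) and the tertiary allylic alcohol (ionisation under strong acid). The real difficulty is the pair of vicinal all-carbon quaternary centres in one absolute sense; their cis arms can be read as a cis-fused bicyclo[3.3.0]octane with one ring cut. The key step uses the chain alkene: a methyl group cis to a benzyl group on a trisubstituted double bond is the imprint of syn addition of methyl and metal to a terminal alkyne, followed by replacement of the metal by the benzylic carbon of ring A.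

## Logic of the disconnections

From 36 back to 33, through 35 and 34, no skeletal bond is cut. The phenolic O–H becomes an O–Si bond and both C=O groups become silyl-protected carbinols. The reason is that a ketone and an enone would not survive AlMe3, and that once the carbonyls exist the molecule is base-sensitive, so they are made last; the phenol has to stay masked while the alcohols are oxidised. The gain is that 33 has no carbonyl group and no acidic hydrogen. The demand is threefold: the alcohol silyl ethers must come off beside the aryl silyl ether, the oxidation must spare the tertiary alcohol and ring A, and the last desilylation must not be basic.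

From 33 to 24 and 31, two bonds are cut: the bond between the benzylic CH2 of ring A and the alkene CH, and the bond between the other alkene carbon and its methyl group. Both lie on the same side of the double bond, so one syn addition to an alkyne explains the geometry. The gain is two fragments of about equal size and a terminal alkyne in place of a stereodefined trisubstituted alkene. The demand is regioselective syn-methylmetalation, coupling with retention, and four silyl ethers that tolerate AlMe3.

From 24 through 23 to 19 and 20, the bond between the chain carbinol carbon and the propargylic CH2 is cut. The carbinol carbon is an aldehyde carbon in disguise, and 20 supplies the three alkyne carbons. The gain is that the aldehyde is stored in the ring–chain tautomer 19 and needs no protecting group. The demand is a propargyl, not an allenyl, product; the configuration of the carbinol does not matter.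

From 19 through 18 to 11 and 15, the bond between the carbinol carbon on C1 of ring B and the alkene carbon is cut. The aldehyde sits on a quaternary carbon and cannot enolise, and the alkenyl metal delivers the whole oxygenated five-carbon unit with its E geometry. The new alkoxide and the acid arm close a six-membered lactone, which tells the two arms apart without extra protecting groups. The demand is addition to a hindered aldehyde beside a carboxylate.

From 15 through 13 to 12, the C–I bond is traced to a terminal alkyne by syn hydrometalation. The gain is a commercial alkynol; the demand is clean E selectivity.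

From 11 through 10 to 8, the aldehyde carbon and the acid carbon are reconnected as an enol ether double bond, which closes a second five-membered ring. The reason is that cis arms equal a cis ring fusion, and that 8 has a mirror plane: a chiral base that picks one of two enantiotopic CH2 groups sets both quaternary centres at once. The gain is two quaternary stereocentres reduced to a meso ketone. The demand is high enantiotopic-group selectivity and a clean oxidative cleavage.

From 8 through 5 and 4 to 3, and then to 1 and two molecules of 2, the second carbonyl is first put back (as ketal, then ketone) and then four C–C bonds of the bicycle are cut. The reason is that 4 arises in one condensation with the cis fusion and both methyl groups in place. The demand is differentiation of two identical ketones and a deoxygenation that the ketal survives.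

From 31 through 29, 28, 27 and 26 to 25, the C–Cl bond goes back to an alcohol and an aldehyde, the bond between ring A and the formyl carbon is cut, and the O–Me and O–Si bonds are removed. The free phenol directs the one-carbon unit to its only open ortho position, and the two hydroxyls of 25 differ in steric access. The demand is regioselective mono-silylation and an aryl silyl ether that survives carbonate and borohydride.

## Other disconnections considered

Alternative 1: The cut removes in one stroke the two bonds that leave ring B at its quaternary carbons, C2–CH2 of the keto arm and C1–C(=O) of the enone.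
- **Forward step.** The photoexcited dioxinone A1, 2-tert-butyl-6-methyl-1,3-dioxin-4-one (whichever enantiomer leads to A4), would add across the tetrasubstituted double bond of 1,2-dimethylcyclopentene A2 to give the cyclobutane photoadduct A3. Opening of the acetal and retro-aldol cleavage (De Mayo sequence) would give keto acid A4, 2-[(1R,2R)-2-acetyl-1,2-dimethylcyclopentyl]acetic acid.
- **In favour.** A2 is symmetric, so no regiochemical question arises. The cis fusion in A3 forces both arms onto one face. Both quaternary carbons and both arms come in one step. A4 is already differentiated: its acid arm is that of 11, and its methyl ketone holds the carbonyl and α-carbon of the enone, so an aldol condensation with a protected α-hydroxy aldehyde could finish that arm.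
- **Against.** The absolute configuration depends on which face of A1 is attacked, and the only bias is a tert-butyl group on the far side of the ring. Addition to a tetrasubstituted alkene runs through a 1,4-biradical that can revert. Photochemistry at scale and the volatility of A2 are practical burdens, and A1 itself costs several steps.
- **Comparison.** A4 would feed the same alkyne and the same union with 31, so the plans differ only before 18. On step economy the alternative is the better (one photochemical step plus fragmentation against six steps to 11, with two more enone carbons on board). On relative configuration the two are equal, since ring fusion fixes cis in both. On absolute configuration the chosen plan is the more predictable, because enantiotopic-group selection by a chiral amide on this ketone class is an established reaction type and can be backed by a resolution.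

Alternative 2: The cut is the ring bond between the two quaternary carbons of ring B.
- **Forward step.** (S)-Citronellol A5 would be turned into diazo ester A6, methyl (6S)-8-(tert-butyldimethylsilyloxy)-2-diazo-6-methyloctanoate. Rh2(O2CCMe3)4 would generate a carbenoid that inserts into the tertiary C–H bond with retention, closing the ring as ester A7. C-methylation of the ester enolate of A7 would then set the second quaternary carbon.
- **In favour.** The first quaternary centre comes from the chiral pool by a mechanistically secure retentive insertion. Five-membered ring formation at a tertiary C–H bond is the preferred mode. The ester carbon and the silyloxyethyl arm of A7 map directly onto the two arms of 11.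
- **Against.** β-Hydride elimination of the alkyl carbenoid competes. The second centre depends on how well the enolate face distinguishes a methyl group from a silyloxyethyl group on the neighbouring quaternary carbon; the sense is right (methyl enters anti to the larger arm) but the difference is small. The enantiomeric purity of A5 varies with its source, and a diazo compound has to be handled.
- **Comparison.** On step economy the two are about equal (roughly seven steps to the stage of 11). The alternative is better in needing no stoichiometric chiral base at very low temperature and in the security of the first centre. The chosen plan is better on relative configuration, because the cis relation of the two centres is locked by the ring fusion of 8, whereas here it rests on a modest 1,2-induction.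

Alternative 3: The cut is the ring bond between C1 of ring B and its neighbouring ring CH2, which in retrosynthesis expands the cyclopentane to an epoxycyclohexane.
- **Forward step.** A Johnson–Claisen rearrangement of (R)-2,3-dimethylcyclohex-2-en-1-ol A8 would set the first quaternary carbon by suprafacial transfer. After reduction, silylation and epoxidation, epoxide A9 would be opened by a Lewis acid such as BF3·OEt2 at its tertiary carbon, and the ring CH2 on the other oxirane carbon would shift to give aldehyde A10.
- **In favour.** Chirality transfer in the Claisen step is reliable. A10 carries the aldehyde on C1 and the two-carbon arm at the alcohol oxidation level, so the alkenyl addition could follow without a carboxylate in the way. If the shift is concerted, the CH2 enters anti to the departing oxygen, so the oxirane must sit on the face that carries the arm; that face could be reached by a hydroxyl-directed epoxidation (VO(acac)2, tert-butyl hydroperoxide) before silylation.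
- **Against.** The tertiary cation next to a quaternary carbon has other outlets: hydride shift to a ketone, 1,2-shift of methyl or of the arm, and capture by the ether oxygen to form a tetrahydrofuran. A long-lived cation would also erode the stereospecificity and give the trans-dimethyl epimer.
- **Comparison.** On step economy the alternative is equal or slightly better (about six steps to a compound more advanced than 11), and it avoids the cryogenic chiral base, which is an operational advantage. On mechanism the chosen plan is the more predictable: it has one selectivity question (which enantiotopic CH2 is deprotonated), while here the face of epoxidation and the choice of migrating group must both go the right way.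

Key step: step 18

Assumption 1: the carbinol carbons made in steps 9 and 11 are formed without control and carried as epimer mixtures; the SMILES show one epimer each, and both centres become carbonyl carbons in step 20.

Assumption 2: which antipode of the lithium amide gives 10 and not its mirror image has to be fixed in a trial run; both antipodes are equally available.

Assumption 3: ring B of 36 is (1R,2R) with cis methyl groups, and 24, 31 and 33 agree with this and with the substitution of ring A, so no structure needs correction. Two points are added to the plan: one carbonyl of 4 is removed before the desymmetrisation (steps 3 and 4), and the last desilylation is run without base.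

## Route

Step 1
Reactants: 1 butane-2,3-dione; 2 dimethyl 3-oxopentanedioate (2 equiv)
Product: 3 tetramethyl cis-3,7-dihydroxy-1,5-dimethylbicyclo[3.3.0]octa-2,6-diene-2,4,6,8-tetracarboxylate (bis-enol of the tetraester)
Conditions: aq. NaHCO3 (pH ca. 8), rt
Reagents that add atoms: none
Why: Weiss–Cook condensation: two aldol and two Michael-type ring closures of the keto diester on the 1,2-diketone build the bicyclo[3.3.0]octane; the thermodynamically favoured cis fusion puts the two methyl groups on one face.

Step 2
Reactants: 3 tetraester bis-enol
Product: 4 cis-1,5-dimethylbicyclo[3.3.0]octane-3,7-dione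
Conditions: 1 M aq. HCl, AcOH, reflux
Reagents that add atoms: none
Why: Acid hydrolysis of the four β-keto esters and decarboxylation of the β-keto acids; the quaternary bridgeheads cannot epimerise.

Step 3
Reactants: 4 cis-1,5-dimethylbicyclo[3.3.0]octane-3,7-dione
Product: 5 mono(2,2-dimethylpropane-1,3-diyl) ketal of 4
Conditions: 2,2-dimethylpropane-1,3-diol (1 equiv), p-TsOH·H2O (cat.), toluene, reflux, Dean–Stark
Reagents that add atoms: 2,2-dimethylpropane-1,3-diol, CC(C)(CO)CO
Why: Acid-catalysed ketalisation with azeotropic removal of water; one equivalent of diol favours the mono-ketal, and recovered 4 and bis-ketal are returned to the equilibration.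

Step 4
Reactants: 5 mono-ketal
Product: 8 cis-1,5-dimethylbicyclo[3.3.0]octan-3-one (meso), via hydrazone 6 (not isolated), via deoxygenated ketal 7 (not isolated)
Conditions: N2H4·H2O, KOH, diethylene glycol, 130 then 200 °C; 2 M aq. HCl, THF, rt
Reagents that add atoms: water, O
Why: Wolff–Kishner reduction (Huang-Minlon procedure) removes the free carbonyl while the ketal is inert to hot alkali; aqueous acid in the work-up then frees the remaining ketone, whose oxygen comes from water.

Step 5
Reactants: 8 cis-1,5-dimethylbicyclo[3.3.0]octan-3-one
Product: 10 trimethyl{[(3aS,6aR)-3a,6a-dimethyl-1,3a,4,5,6,6a-hexahydropentalen-2-yl]oxy}silane, via lithium enolate 9 (not isolated)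
Conditions: C2-symmetric bis(1-phenylethyl)amine (enantiomer giving 10), n-BuLi, LiCl, TMSCl, THF, −100 → −78 °C
Reagents that add atoms: chlorotrimethylsilane, C[Si](C)(C)Cl
Why: Enantiotopic-group-selective deprotonation of a meso cis-bicyclo[3.3.0]octan-3-one by a chiral lithium amide with in situ silyl trapping, under kinetic control; the choice between the two mirror-image α-CH2 groups fixes the absolute configuration of both quaternary carbons at once.

Step 6
Reactants: 10 silyl enol ether
Product: 11 2-[(1R,2R)-2-formyl-1,2-dimethylcyclopentyl]acetic acid
Conditions: O3, CH2Cl2, −78 °C; Me2S, −78 °C → rt; H2O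
Reagents that add atoms: ozone, [O-][O+]=O
Why: Ozonolysis of a silyl enol ether cuts the ring between the oxygenated carbon (silyl ester, hydrolysed to the acid) and the CH carbon (aldehyde after reduction of the peroxide); both stereocentres are quaternary and the aldehyde cannot enolise, so nothing epimerises.

Step 7
Reactants: 12 2-methylbut-3-yn-2-ol
Product: 13 triethyl[(2-methylbut-3-yn-2-yl)oxy]silane
Conditions: TESCl, imidazole, DMAP (cat.), DMF, rt
Reagents that add atoms: chlorotriethylsilane, CC[Si](Cl)(CC)CC
Why: Silylation of a tertiary propargylic alcohol with a silyl chloride, imidazole and a nucleophilic catalyst.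

Step 8
Reactants: 13 silyl ether of the alkynol
Product: 15 triethyl{[(E)-4-iodo-2-methylbut-3-en-2-yl]oxy}silane, via alkenylzirconocene chloride 14 (not isolated)
Conditions: Cp2Zr(H)Cl, THF, rt; I2, 0 °C
Reagents that add atoms: iodine, II
Why: Hydrozirconation adds Zr–H syn with zirconium at the terminal carbon, and iodinolysis with retention gives the (E)-iodide.

Step 9
Reactants: 11 aldehyde acid; 15 (E)-alkenyl iodide
Product: 18 (4aR,7aR)-4a,7a-dimethyl-1-[(E)-3-methyl-3-(triethylsilyloxy)but-1-enyl]hexahydrocyclopenta[c]pyran-3(1H)-one (C1 epimers), via alkenyllithium 16 (not isolated), via hydroxy acid 17 (not isolated)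
Conditions: 15 (2.3 equiv), n-BuLi (2.2 equiv), Et2O, −78 °C; 11, THF, −78 → −20 °C; 1 M aq. HCl to pH 4, 0 °C; EDC·HCl, DMAP (cat.), CH2Cl2, rt
Reagents that add atoms: none
Why: Iodine–lithium exchange and 1,2-addition: the first equivalent of 16 turns the acid into its lithium carboxylate, which is inert at low temperature, and the second adds to the hindered, non-enolisable aldehyde; carbodiimide lactonisation of the cis arms closes the six-membered lactone. The slight excess of iodide over n-BuLi leaves no butyllithium, and tert-butyllithium is avoided.

Step 10
Reactants: 18 lactone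
Product: 19 (4aR,7aR)-4a,7a-dimethyl-1-[(E)-3-methyl-3-(triethylsilyloxy)but-1-enyl]octahydrocyclopenta[c]pyran-3-ol (lactol)
Conditions: i-Bu2AlH, CH2Cl2, −78 °C; aq. potassium sodium tartrate
Reagents that add atoms: none
Why: Partial reduction of a six-membered lactone with i-Bu2AlH at −78 °C stops at the aluminium hemiacetal, which gives the lactol on work-up.

Step 11
Reactants: 19 lactol; 20 3-bromoprop-1-yne (propargyl bromide)
Product: 23 (2E)-1-[(1R,2R)-2-(2-hydroxypent-4-ynyl)-1,2-dimethylcyclopentyl]-4-methyl-4-(triethylsilyloxy)pent-2-en-1-ol (carbinol epimers), via hydroxy aldehyde 21 (not isolated), via allenylzinc bromide 22 (not isolated)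
Conditions: Zn dust, THF–sat. aq. NH4Cl, 0 °C → rt
Reagents that add atoms: none
Why: Zinc Barbier reaction: 22 adds through its γ-carbon (SE2′) to aldehyde 21, the open tautomer of 19, and gives the homopropargylic alcohol; the near-neutral medium spares the tertiary silyl ether, and zinc avoids mercury-activated magnesium.

Step 12
Reactants: 23 diol
Product: 24 5-[(1R,2R)-1,2-dimethyl-2-{(2E)-4-methyl-1,4-bis(triethylsilyloxy)pent-2-enyl}cyclopentyl]-4-(triethylsilyloxy)pent-1-yne
Conditions: TESOTf, 2,6-lutidine, CH2Cl2, −78 → 0 °C
Reagents that add atoms: triethylsilyl trifluoromethanesulfonate, CC[Si](CC)(CC)OS(=O)(=O)C(F)(F)F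
Why: A silyl triflate with a hindered pyridine base silylates both secondary alcohols, including the hindered allylic one, and leaves the terminal alkyne alone.

Step 13
Reactants: 25 2-methylhydroquinone
Product: 26 4-(tert-butyldimethylsilyloxy)-2-methylphenol
Conditions: TBSCl (1.0 equiv), imidazole, DMF, 0 °C
Reagents that add atoms: tert-butylchlorodimethylsilane, CC(C)(C)[Si](C)(C)Cl
Why: Sterically controlled mono-silylation: the hydroxyl next to the methyl group reacts more slowly than the unhindered one; regioisomer and bis-ether are removed by chromatography.

Step 14
Reactants: 26 mono-silyl ether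
Product: 27 5-(tert-butyldimethylsilyloxy)-2-hydroxy-3-methylbenzaldehyde
Conditions: MgCl2, Et3N, (CH2O)n, MeCN, reflux
Reagents that add atoms: paraformaldehyde (as formaldehyde), C=O
Why: Magnesium-mediated ortho-formylation of a phenol: the magnesium phenoxide delivers formaldehyde to the ortho carbon and a second formaldehyde accepts hydride; the only free ortho position is the one opposite the methyl group.

Step 15
Reactants: 27 salicylaldehyde
Product: 28 5-(tert-butyldimethylsilyloxy)-2-methoxy-3-methylbenzaldehyde
Conditions: MeI, K2CO3, acetone, 40 °C
Reagents that add atoms: iodomethane, CI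
Why: Williamson O-methylation of the acidic salicylaldehyde hydroxyl; dry carbonate in acetone has no nucleophile to attack the aryl silyl ether.

Step 16
Reactants: 28 methoxy aldehyde
Product: 29 [5-(tert-butyldimethylsilyloxy)-2-methoxy-3-methylphenyl]methanol
Conditions: NaBH4, THF–MeOH, 0 °C
Reagents that add atoms: none
Why: Borohydride reduction of an aryl aldehyde; short exposure at 0 °C keeps the aryl silyl ether intact.

Step 17
Reactants: 29 benzyl alcohol
Product: 31 5-(tert-butyldimethylsilyloxy)-2-methoxy-3-methylbenzyl chloride, via mesylate 30 (not isolated)
Conditions: MsCl, Et3N, THF, 0 °C; LiCl, rt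
Reagents that add atoms: lithium chloride, [Li+].[Cl-]; methanesulfonyl chloride, CS(=O)(=O)Cl (its chloride ion is an equivalent chloride source)
Why: Mesylation followed by SN2 displacement by chloride at the activated benzylic carbon; no strong acid is generated.

Step 18
Reactants: 24 terpenoid alkyne; 31 benzyl chloride
Product: 33 tert-butyl(4-methoxy-3-methyl-5-{(2E)-3-methyl-5-(triethylsilyloxy)-6-[(1R,2R)-1,2-dimethyl-2-{(2E)-4-methyl-1,4-bis(triethylsilyloxy)pent-2-enyl}cyclopentyl]hex-2-enyl}phenoxy)dimethylsilane, via alkenyldimethylalane 32 (not isolated)
Conditions: AlMe3 (3 equiv), Cp2ZrCl2 (0.3 equiv), CH2Cl2, 0 °C → rt; evaporate; 31, Pd(PPh3)4 (5 mol %), THF, rt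
Reagents that add atoms: trimethylaluminium, C[Al](C)C
Why: AlMe3 and Cp2ZrCl2 form a methylzirconocene–chloroalane pair that adds methyl and metal across the terminal alkyne through a four-centre transition state, methyl to the internal carbon and metal to the terminus, and exchange leaves the configurationally stable (E)-alkenyldimethylalane 32 (zirconium-catalysed methylalumination). Zerovalent palladium from Pd(PPh3)4 then inserts into the benzylic C–Cl bond of 31, the alkenyl group passes from aluminium to divalent palladium, and reductive elimination forms the vinyl–benzyl bond with retention; the closest known reaction type is the palladium- or nickel-catalysed coupling of alkenylalanes with benzylic halides used for prenylated arenes. No ring is closed and no stereocentre is formed; the one stereochemical element created is the alkene geometry, which follows from the syn addition, so that methyl and benzyl end up cis. The step needs regioselectivity, which the steric difference between the alkyne hydrogen and the branched homopropargylic substituent secures. It also needs the alkenyl group to transfer faster than the methyl groups on aluminium, which is general for such alanes and is helped by removing excess AlMe3 before the coupling. The substrate has no carbonyl group and no acidic hydrogen apart from the alkyne C–H, so the reagent is not consumed, and THF in the second stage tames the Lewis acidity of the Me2AlCl formed and so protects the allylic silyl ethers and the electron-rich benzyl chloride from ionisation. Because the alkene is made in its final position directly from an alkyne, there is no allyl intermediate through which the double bond could move or isomerise.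

Step 19
Reactants: 33 coupled product
Product: 34 (2E)-1-[(1R,2R)-2-{(4E)-6-[5-(tert-butyldimethylsilyloxy)-2-methoxy-3-methylphenyl]-2-hydroxy-4-methylhex-4-enyl}-1,2-dimethylcyclopentyl]-4-methylpent-2-ene-1,4-diol
Conditions: HF·pyridine, pyridine, THF, 0 °C → rt
Reagents that add atoms: none
Why: Acidic fluoride cleaves triethylsilyl ethers of alcohols much faster than an aryl tert-butyldimethylsilyl ether, and the pyridine buffer keeps the tertiary allylic alcohol from ionising.

Step 20
Reactants: 34 triol
Product: 35 (2E)-1-[(1R,2R)-2-{(4E)-6-[5-(tert-butyldimethylsilyloxy)-2-methoxy-3-methylphenyl]-4-methyl-2-oxohex-4-enyl}-1,2-dimethylcyclopentyl]-4-hydroxy-4-methylpent-2-en-1-one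
Conditions: Dess–Martin periodinane, pyridine, CH2Cl2, 0 °C → rt
Reagents that add atoms: none
Why: Dess–Martin oxidation of both secondary alcohols to the ketone and the enone; the tertiary alcohol cannot be oxidised, the silyl ether shields the phenol from quinone formation, and the pyridine buffer keeps the β,γ-double bond out of conjugation.

Step 21
Reactants: 35 silyl-protected diketone
Product: 36 (2E)-4-hydroxy-1-[(1R,2R)-2-{(4E)-6-(5-hydroxy-2-methoxy-3-methylphenyl)-4-methyl-2-oxohex-4-enyl}-1,2-dimethylcyclopentyl]-4-methylpent-2-en-1-one
Conditions: KHF2, MeOH, rt
Reagents that add atoms: none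
Why: Bifluoride in methanol cleaves aryl silyl ethers at room temperature in a weakly acidic medium, so the β,γ-unsaturated ketone should neither isomerise nor undergo aldol closure onto the enone carbonyl.

## Compound list

1 | butane-2,3-dione | CC(=O)C(C)=O | starting material
2 | dimethyl 3-oxopentanedioate | COC(=O)CC(=O)CC(=O)OC | starting material
3 | tetramethyl cis-3,7-dihydroxy-1,5-dimethylbicyclo[3.3.0]octa-2,6-diene-2,4,6,8-tetracarboxylate (ester-bearing sp3 carbons epimerisable) | COC(=O)C1=C(O)C(C(=O)OC)[C@]2(C)C(C(=O)OC)=C(O)C(C(=O)OC)[C@]12C | intermediate
4 | cis-1,5-dimethylbicyclo[3.3.0]octane-3,7-dione | O=C1C[C@]2(C)CC(=O)C[C@]2(C)C1 | intermediate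
5 | cis-1,5-dimethylbicyclo[3.3.0]octane-3,7-dione mono(2,2-dimethylpropane-1,3-diyl) ketal | O=C1C[C@]2(C)CC3(C[C@]2(C)C1)OCC(C)(C)CO3 | intermediate
6 | hydrazone of 5 | NN=C1C[C@]2(C)CC3(C[C@]2(C)C1)OCC(C)(C)CO3 | intermediate (not isolated)
7 | cis-1,5-dimethylbicyclo[3.3.0]octan-3-one 2,2-dimethylpropane-1,3-diyl ketal | CC1(C)COC2(C[C@]3(C)CCC[C@]3(C)C2)OC1 | intermediate (not isolated)
8 | cis-1,5-dimethylbicyclo[3.3.0]octan-3-one (meso) | O=C1C[C@]2(C)CCC[C@]2(C)C1 | intermediate
9 | lithium enolate of 8, double bond towards the later formyl-bearing carbon | [Li]OC1=C[C@]2(C)CCC[C@]2(C)C1 | intermediate (not isolated)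
10 | trimethyl{[(3aS,6aR)-3a,6a-dimethyl-1,3a,4,5,6,6a-hexahydropentalen-2-yl]oxy}silane | C[Si](C)(C)OC1=C[C@]2(C)CCC[C@]2(C)C1 | intermediate
11 | 2-[(1R,2R)-2-formyl-1,2-dimethylcyclopentyl]acetic acid | OC(=O)C[C@@]1(C)CCC[C@@]1(C)C=O | intermediate
12 | 2-methylbut-3-yn-2-ol | CC(C)(O)C#C | starting material
13 | triethyl[(2-methylbut-3-yn-2-yl)oxy]silane | CC[Si](CC)(CC)OC(C)(C)C#C | intermediate
14 | chlorobis(cyclopentadienyl)[(E)-3-methyl-3-(triethylsilyloxy)but-1-enyl]zirconium (cyclopentadienyl rings drawn σ-bonded) | CC[Si](CC)(CC)OC(C)(C)/C=C/[Zr](Cl)(C1C=CC=C1)C1C=CC=C1 | intermediate (not isolated)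
15 | triethyl{[(E)-4-iodo-2-methylbut-3-en-2-yl]oxy}silane | CC[Si](CC)(CC)OC(C)(C)/C=C/I | intermediate
16 | (E)-3-methyl-3-(triethylsilyloxy)but-1-enyllithium | [Li]/C=C/C(C)(C)O[Si](CC)(CC)CC | intermediate (not isolated)
17 | 2-[(1R,2R)-2-{(2E)-1-hydroxy-4-methyl-4-(triethylsilyloxy)pent-2-enyl}-1,2-dimethylcyclopentyl]acetic acid (carbinol: one epimer drawn) | OC(=O)C[C@@]1(C)CCC[C@@]1(C)[C@@H](O)/C=C/C(C)(C)O[Si](CC)(CC)CC | intermediate (not isolated)
18 | (4aR,7aR)-4a,7a-dimethyl-1-[(E)-3-methyl-3-(triethylsilyloxy)but-1-enyl]hexahydrocyclopenta[c]pyran-3(1H)-one (C1: one epimer drawn) | O=C1C[C@@]2(C)CCC[C@@]2(C)[C@H](/C=C/C(C)(C)O[Si](CC)(CC)CC)O1 | intermediate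
19 | (4aR,7aR)-4a,7a-dimethyl-1-[(E)-3-methyl-3-(triethylsilyloxy)but-1-enyl]octahydrocyclopenta[c]pyran-3-ol (anomers; C1: one epimer drawn) | OC1C[C@@]2(C)CCC[C@@]2(C)[C@H](/C=C/C(C)(C)O[Si](CC)(CC)CC)O1 | intermediate
20 | 3-bromoprop-1-yne (propargyl bromide) | C#CCBr | starting material
21 | 2-[(1R,2R)-2-{(2E)-1-hydroxy-4-methyl-4-(triethylsilyloxy)pent-2-enyl}-1,2-dimethylcyclopentyl]acetaldehyde (open tautomer of 19) | O=CC[C@@]1(C)CCC[C@@]1(C)[C@@H](O)/C=C/C(C)(C)O[Si](CC)(CC)CC | intermediate (not isolated)
22 | propa-1,2-dienylzinc bromide (allenylzinc bromide) | C=C=C[Zn]Br | intermediate (not isolated)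
23 | (2E)-1-[(1R,2R)-2-(2-hydroxypent-4-ynyl)-1,2-dimethylcyclopentyl]-4-methyl-4-(triethylsilyloxy)pent-2-en-1-ol (carbinols: one epimer drawn) | C#CC[C@H](O)C[C@@]1(C)CCC[C@@]1(C)[C@@H](O)/C=C/C(C)(C)O[Si](CC)(CC)CC | intermediate
24 | 5-[(1R,2R)-1,2-dimethyl-2-{(2E)-4-methyl-1,4-bis(triethylsilyloxy)pent-2-enyl}cyclopentyl]-4-(triethylsilyloxy)pent-1-yne (carbinols: one epimer drawn) | C#CC[C@H](O[Si](CC)(CC)CC)C[C@@]1(C)CCC[C@@]1(C)[C@@H](O[Si](CC)(CC)CC)/C=C/C(C)(C)O[Si](CC)(CC)CC | intermediate
25 | 2-methylhydroquinone | Cc1cc(O)ccc1O | starting material
26 | 4-(tert-butyldimethylsilyloxy)-2-methylphenol | Cc1cc(O[Si](C)(C)C(C)(C)C)ccc1O | intermediate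
27 | 5-(tert-butyldimethylsilyloxy)-2-hydroxy-3-methylbenzaldehyde | Cc1cc(O[Si](C)(C)C(C)(C)C)cc(C=O)c1O | intermediate
28 | 5-(tert-butyldimethylsilyloxy)-2-methoxy-3-methylbenzaldehyde | COc1c(C)cc(O[Si](C)(C)C(C)(C)C)cc1C=O | intermediate
29 | [5-(tert-butyldimethylsilyloxy)-2-methoxy-3-methylphenyl]methanol | COc1c(C)cc(O[Si](C)(C)C(C)(C)C)cc1CO | intermediate
30 | 5-(tert-butyldimethylsilyloxy)-2-methoxy-3-methylbenzyl methanesulfonate | COc1c(C)cc(O[Si](C)(C)C(C)(C)C)cc1COS(C)(=O)=O | intermediate (not isolated)
31 | 5-(tert-butyldimethylsilyloxy)-2-methoxy-3-methylbenzyl chloride | COc1c(C)cc(O[Si](C)(C)C(C)(C)C)cc1CCl | intermediate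
32 | (E)-alkenyldimethylalane from syn-methylalumination of 24 (aluminium at the former alkyne terminus, cis to the new methyl) | C[Al](C)/C=C(\C)C[C@H](O[Si](CC)(CC)CC)C[C@@]1(C)CCC[C@@]1(C)[C@@H](O[Si](CC)(CC)CC)/C=C/C(C)(C)O[Si](CC)(CC)CC | intermediate (not isolated)
33 | tert-butyl(4-methoxy-3-methyl-5-{(2E)-3-methyl-5-(triethylsilyloxy)-6-[(1R,2R)-1,2-dimethyl-2-{(2E)-4-methyl-1,4-bis(triethylsilyloxy)pent-2-enyl}cyclopentyl]hex-2-enyl}phenoxy)dimethylsilane (carbinols: one epimer drawn) | COc1c(C)cc(O[Si](C)(C)C(C)(C)C)cc1C/C=C(\C)C[C@H](O[Si](CC)(CC)CC)C[C@@]1(C)CCC[C@@]1(C)[C@@H](O[Si](CC)(CC)CC)/C=C/C(C)(C)O[Si](CC)(CC)CC | intermediate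
34 | (2E)-1-[(1R,2R)-2-{(4E)-6-[5-(tert-butyldimethylsilyloxy)-2-methoxy-3-methylphenyl]-2-hydroxy-4-methylhex-4-enyl}-1,2-dimethylcyclopentyl]-4-methylpent-2-ene-1,4-diol (carbinols: one epimer drawn) | COc1c(C)cc(O[Si](C)(C)C(C)(C)C)cc1C/C=C(\C)C[C@H](O)C[C@@]1(C)CCC[C@@]1(C)[C@@H](O)/C=C/C(C)(C)O | intermediate
35 | (2E)-1-[(1R,2R)-2-{(4E)-6-[5-(tert-butyldimethylsilyloxy)-2-methoxy-3-methylphenyl]-4-methyl-2-oxohex-4-enyl}-1,2-dimethylcyclopentyl]-4-hydroxy-4-methylpent-2-en-1-one | COc1c(C)cc(O[Si](C)(C)C(C)(C)C)cc1C/C=C(\C)CC(=O)C[C@@]1(C)CCC[C@@]1(C)C(=O)/C=C/C(C)(C)O | intermediate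
36 | (2E)-4-hydroxy-1-[(1R,2R)-2-{(4E)-6-(5-hydroxy-2-methoxy-3-methylphenyl)-4-methyl-2-oxohex-4-enyl}-1,2-dimethylcyclopentyl]-4-methylpent-2-en-1-one | COc1c(C)cc(O)cc1C/C=C(\C)CC(=O)C[C@@]1(C)CCC[C@@]1(C)C(=O)/C=C/C(C)(C)O | target

## Step count and least certain steps

Total: 21 steps. Longest linear sequence: 14 steps (steps 1–6, 9–12 and 18–21). The side branches are steps 7–8 (two steps) and steps 13–17 (five steps).

Step 18 (key step). The methylalumination may be slow or lose regioselectivity because three silyloxy groups tie up the aluminium reagent. The Lewis acid may ionise an allylic silyl ether. Methyl instead of alkenyl may be transferred to palladium, or the electron-rich benzyl chloride may self-alkylate under Me2AlCl. The fallback reverses the polarity of the coupling. It sets out from 24 and 31 and comes back at 33. Alane 32, made from 24 as before, is quenched with iodine to give the isolable (E)-alkenyl iodide F1, on which regiochemistry and geometry can be checked. Chloride 31 is converted with zinc dust and LiCl in THF into benzylzinc chloride F2. F1 and F2 are then joined by a Negishi coupling with Pd(PPh3)4 in THF, in which the alkenyl iodide undergoes oxidative addition to zerovalent palladium with retention, to give 33.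

Step 5. The chiral amide may discriminate poorly between the two hindered enantiotopic CH2 groups, or the enolate may equilibrate before it is trapped; either would lower the enantiomeric purity that every later compound inherits. The fallback replaces the chiral base by an enzymatic resolution with recycling. It sets out from 8 and comes back at 11. Ketone 8 is heated with isopropenyl acetate and p-TsOH to give the racemic enol acetate, that is, enol acetate F3 together with the antipodal enol acetate F4. A lipase, chosen by screening so that it attacks F4, transfers the acetyl group of F4 to butan-1-ol and returns meso 8 for another round, while F3 remains. Ozonolysis of F3 (O3, CH2Cl2, −78 °C; Me2S; water to hydrolyse the mixed anhydride) gives 11.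

Step 9. The lithium carboxylate may precipitate and leave the hindered aldehyde only partly converted, or the lactonisation of the hindered allylic alcohol may stall. The fallback removes the acidic proton and uses a chromium-mediated addition. It sets out from 11 and 15 and comes back at 18. Acid 11 is methylated (MeI, K2CO3, DMF) to the methyl ester F5. A Nozaki–Hiyama–Kishi coupling of F5 with 15 (CrCl2, catalytic NiCl2, DMF) adds the alkenyl group to the aldehyde only and gives hydroxy ester F6, which is lactonised to 18 with a catalytic amount of pyridinium p-toluenesulfonate in toluene, with loss of methanol.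

Step 19. Cleavage of the hindered tertiary and neopentyl-type silyl ethers may be incomplete, the aryl silyl ether may be lost early, or acid may cause allylic transposition of the unmasked ene-diol. The fallback no longer aims at full unmasking before the oxidation. It sets out from 33 and comes back at 36, bypassing 34 and 35. Pyridinium p-toluenesulfonate in MeOH–CH2Cl2 at 0 °C frees only the two secondary carbinols to give diol F7, which keeps the tertiary silyl ether. Dess–Martin oxidation with pyridine gives diketone F8. Fluoride buffered with acetic acid (TBAF–AcOH, THF, 0 °C) then removes the tertiary triethylsilyl and the aryl silyl group together to give 36.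

Step 21. If the fluoride medium is not inert, the β,γ-double bond may migrate into conjugation or the chain enolate may close onto the enone carbonyl. The fallback frees the phenol before any carbonyl exists and re-masks it with a group that leaves under neutral conditions. It sets out from 34 and comes back at 36. TBAF in THF cleaves the aryl silyl ether of 34 to tetraol F9. Allyl chloroformate with aqueous NaHCO3 in CH2Cl2 acylates the phenol selectively to allyl carbonate F10. Dess–Martin oxidation with pyridine gives diketone carbonate F11. Pd(PPh3)4 with dimedone in THF removes the allyloxycarbonyl group through a π-allyl complex of divalent palladium, with loss of carbon dioxide, and gives 36.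

## Further compounds

F1 | step 18 | (E)-alkenyl iodide from iodinolysis of 32 | I/C=C(\C)C[C@H](O[Si](CC)(CC)CC)C[C@@]1(C)CCC[C@@]1(C)[C@@H](O[Si](CC)(CC)CC)/C=C/C(C)(C)O[Si](CC)(CC)CC
F2 | step 18 | [5-(tert-butyldimethylsilyloxy)-2-methoxy-3-methylbenzyl]zinc chloride | COc1c(C)cc(O[Si](C)(C)C(C)(C)C)cc1C[Zn]Cl
F3 | step 5 | (3aS,6aR)-3a,6a-dimethyl-1,3a,4,5,6,6a-hexahydropentalen-2-yl acetate | CC(=O)OC1=C[C@]2(C)CCC[C@]2(C)C1
F4 | step 5 | (3aR,6aS)-3a,6a-dimethyl-1,3a,4,5,6,6a-hexahydropentalen-2-yl acetate | CC(=O)OC1=C[C@@]2(C)CCC[C@@]2(C)C1
F5 | step 9 | methyl 2-[(1R,2R)-2-formyl-1,2-dimethylcyclopentyl]acetate | COC(=O)C[C@@]1(C)CCC[C@@]1(C)C=O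
F6 | step 9 | methyl 2-[(1R,2R)-2-{(2E)-1-hydroxy-4-methyl-4-(triethylsilyloxy)pent-2-enyl}-1,2-dimethylcyclopentyl]acetate | COC(=O)C[C@@]1(C)CCC[C@@]1(C)[C@@H](O)/C=C/C(C)(C)O[Si](CC)(CC)CC
F7 | step 19 | diol from 33 with the tertiary triethylsilyl ether and the aryl silyl ether retained | COc1c(C)cc(O[Si](C)(C)C(C)(C)C)cc1C/C=C(\C)C[C@H](O)C[C@@]1(C)CCC[C@@]1(C)[C@@H](O)/C=C/C(C)(C)O[Si](CC)(CC)CC
F8 | step 19 | diketone with the tertiary triethylsilyl ether and the aryl silyl ether retained | COc1c(C)cc(O[Si](C)(C)C(C)(C)C)cc1C/C=C(\C)CC(=O)C[C@@]1(C)CCC[C@@]1(C)C(=O)/C=C/C(C)(C)O[Si](CC)(CC)CC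
F9 | step 21 | tetraol with free phenol | COc1c(C)cc(O)cc1C/C=C(\C)C[C@H](O)C[C@@]1(C)CCC[C@@]1(C)[C@@H](O)/C=C/C(C)(C)O
F10 | step 21 | aryl allyl carbonate of the triol | COc1c(C)cc(OC(=O)OCC=C)cc1C/C=C(\C)C[C@H](O)C[C@@]1(C)CCC[C@@]1(C)[C@@H](O)/C=C/C(C)(C)O
F11 | step 21 | aryl allyl carbonate of the diketone | COc1c(C)cc(OC(=O)OCC=C)cc1C/C=C(\C)CC(=O)C[C@@]1(C)CCC[C@@]1(C)C(=O)/C=C/C(C)(C)O
A1 | alternative 1 | 2-tert-butyl-6-methyl-1,3-dioxin-4-one (one enantiomer; the acetal carbon is written without its configuration here and in A3) | CC(C)(C)C1OC(=O)C=C(C)O1
A2 | alternative 1 | 1,2-dimethylcyclopentene | CC1=C(C)CCC1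
A3 | alternative 1 | cis-anti-cis tricyclic photoadduct (cyclobutane fused to dioxanone and cyclopentane) | CC(C)(C)C1OC(=O)[C@@H]2[C@@]3(C)CCC[C@@]3(C)[C@]2(C)O1
A4 | alternative 1 | 2-[(1R,2R)-2-acetyl-1,2-dimethylcyclopentyl]acetic acid | OC(=O)C[C@@]1(C)CCC[C@@]1(C)C(C)=O
A5 | alternative 2 | (S)-citronellol | C[C@@H](CCC=C(C)C)CCO
A6 | alternative 2 | methyl (6S)-8-(tert-butyldimethylsilyloxy)-2-diazo-6-methyloctanoate | COC(=O)C(=[N+]=[N-])CCC[C@H](C)CCO[Si](C)(C)C(C)(C)C
A7 | alternative 2 | methyl 2-methyl-2-[2-(tert-butyldimethylsilyloxy)ethyl]cyclopentane-1-carboxylate (ester carbon drawn as one epimer) | CC(C)(C)[Si](C)(C)OCC[C@@]1(C)CCC[C@H]1C(=O)OC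
A8 | alternative 3 | (R)-2,3-dimethylcyclohex-2-en-1-ol | O[C@@H]1CCCC(C)=C1C
A9 | alternative 3 | 1,2-epoxy-1,6-dimethyl-6-[2-(tert-butyldimethylsilyloxy)ethyl]cyclohexane, oxirane on the face of the silyloxyethyl arm | CC(C)(C)[Si](C)(C)OCC[C@@]1(C)CCC[C@H]2O[C@@]12C
A10 | alternative 3 | cis-1,2-dimethyl-2-[2-(tert-butyldimethylsilyloxy)ethyl]cyclopentane-1-carbaldehyde | CC(C)(C)[Si](C)(C)OCC[C@@]1(C)CCC[C@@]1(C)C=O
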